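## The problem

Catechin 7,3'-di-O-gallate (15) is a 2,3-trans-flavan-3-ol. Ring A is fused to the dihydropyran ring C (O1, C2, C3, C4, C4a, C8a), ring B sits on C2, and a free hydroxyl sits on C3. Galloyl esters are on O7 (ring A) and O3' (ring B), while O5 and O4' are free. The three benzene rings can be bought with their oxygens in place, so only ring C has to be built.

The two stereocentres, C2 (R) and C3 (S), are adjacent and trans. There is no third stereocentre to relay from, so the absolute configuration must come from a catalyst or reagent. The relative configuration can come from an alkene geometry if both centres are set together, or from the C2 aryl group directing a later addition at C3.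

On the assembled flavan, O5/O7 and O3'/O4' are too alike to acylate selectively. On the monocyclic precursors they are distinct: in 2,4,6-trihydroxybenzaldehyde only the 4-OH is not hydrogen-bonded to the formyl group, and 4-(benzyloxy)-3-hydroxybenzaldehyde is sold with O4 already masked. The gallates should therefore arrive on the fragments.

The sensitive groups are:
- the two aryl gallates, which do not tolerate hydroxide, alkoxide, hydride or organometallic reagents, and the 3'-ester can migrate to O4' once O4' is free and basic;
- the C2–O1 bond, a benzylic ether para to O4', which ionises under strong acid;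
- the free polyphenol, which oxidises in air when basic.

The enabling feature is that O1–C8a–C4a–C4 is an ortho-quinone methide in latent form, with C4 a plain methylene. The C2–C3 unit, with aryl on C2 and a trans oxygen on C3, is the (E)-enol derivative of the ring B arylacetaldehyde. A [4+2] union of the two makes O1–C2, C3–C4, ring C and both stereocentres at once.

## Retrosynthesis

**15 from 14.** The last operation must be neutral and must free nine hydroxyls without touching two aryl esters. Cutting eight O–benzyl bonds and the O3 benzyl carbonate leads to 14, in which every hydroxyl is masked by a group that falls to hydrogen. The carbonate on O3 is chosen because it leaves as toluene and CO2 in the same step and because the dienophile needs an acylated oxygen (see below).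

**14 from 6 and 12 through 13.** Cutting O1–C2 and C3–C4 splits 14 into two fragments of similar size, each carrying one gallate: salicyl alcohol 6 (rings A, C4, O1) and (E)-enol carbonate 12 (ring B, C2, C3). The neighbouring cuts are weaker for this target. Cutting O1–C2 alone leaves both stereocentres to be made on an open chain and pushes acylation to the end. Cutting C4–C4a needs a Friedel–Crafts reaction on a ring A with two open positions. Forward, 6 loses water to quinone methide 13, which must add 12 with three selectivities: the aryl-bearing carbon to O1, suprafacial addition so that E becomes trans, and one face of 12. An alkyl or silyl enol ether would place its oxygen-bearing carbon on O1. The carbonate oxygen is cross-conjugated and a weak donor, so the 4-benzyloxyphenyl group decides the polarity.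

**12 from 8 through 9, 10 and 11.** Enolising the arylacetaldehyde and acylating on oxygen would give geometric mixtures, yet the trans relationship in 14 depends on pure E. The double bond is therefore made E first and then carried with retention:
- 12 is cut at the carbonate C–O bond to potassium enolate 11;
- 11 comes from enol formate 10 by alkoxide cleavage;
- 10 comes from enal 9 by Baeyer–Villiger oxidation, with alkenyl migration;
- 9 comes from aldehyde 8 by a Wittig reaction with a stabilised ylide.

**8 from 7 and 2.** The ester C–O bond is cut. 7 has a single free phenol, so the 3'-gallate goes on without any selectivity question.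

**6 from 3 and 2 through 4 and 5.** The benzylic alcohol of 6 comes from aldehyde 5 by hydride reduction. The O5 benzyl ether of 5 comes from 4 by mono-etherification of one of two equivalent chelated hydroxyls; this must be done under neutral conditions to keep the aryl ester. The gallate of 4 goes onto the only non-chelated hydroxyl of 3. The benzyl ether lowers the nucleophilicity of ring A and keeps 6 soluble.

**2 from 1.** The acid chloride serves both esterifications.

## Roads not taken

Alternative 1: This route cuts C4–C4a and O1–C2 and lets a cyclohexane-1,3-dione stand in for ring A. L-Proline would condense dione A1 with epoxy aldehyde A2, the Hantzsch ester would reduce the alkylidene dione, and the enol oxygen would open the epoxide at its benzylic carbon to give A3.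
- Merits: A2 is the kind of epoxide that established asymmetric epoxidations deliver in high enantiomeric purity, and opening with inversion gives the trans arrangement stereospecifically. In certainty of absolute configuration this road is better than the chosen one.
- Weak points: A2 is an α-oxygenated aldehyde exposed to an amine catalyst, and its alkylidene dione is a vinylogous acceptor next to an epoxide. Ring A must then be aromatised by dehydrogenation while the C7 silyloxy group sits β to the ketone, so loss of silanol would give the 7-deoxy arene. After that, O5 and O3 must be masked, the silyl ethers removed, two gallates installed and everything deprotected, roughly six operations after ring closure.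
- Comparison: the chosen plan sets against the better stereochemical precedent a single step after ring closure and no acylation on the assembled core.

Alternative 2: This route cuts the C3–C4 double bond of a flav-3-ene. RuCl2(=CHPh)(PCy3)(H2IMes), the second-generation Grubbs catalyst, would close diene A4 to chromene A5. Hydroboration–oxidation of A5 would then place the C3 hydroxyl trans to the C2 aryl group.
- Merits: ring-closing metathesis to 2H-chromenes and the anti hydroboration are both well precedented, so each step stands on firmer ground than the chosen key step.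
- Weak points: the stereocentre of A4 and A5 is allylic, benzylic, para-oxygenated and bears an aryloxy leaving group, so ionisation can erode it. A4 also needs its own enantioselective allylic etherification. After the metathesis about five operations remain: hydroboration, O3 protection, acetal removal, double galloylation and hydrogenolysis.
- Comparison: the chosen plan answers with convergence, both stereocentres in one step and no protecting-group exchange on the flavan. Its fallback for the key step borrows this hydroboration.

Alternative 3: This route builds ring B by cutting C1'–C2' and C5'–C6'. Diene A6 would add thermally to ynone A7 to give cyclohexadiene A8, to be aromatised with the gallate on O3' and a silyl ether on O4'.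
- Merits: a thermal Diels–Alder reaction needs no catalyst, and C3 comes from A7 with fixed configuration.
- Weak points: the O3'/O4' differentiation it achieves is already available in a commercial benzaldehyde. The regiochemistry rests on the modest difference between a silyloxy and an aroyloxy donor. A6 is prone to acyl and silyl shifts. A8 can aromatise by elimination instead of dehydrogenation. C2 must still be set by ketone reduction, and ring C closed at a benzylic carbon that ionises easily.
- Comparison: it is longer than the chosen plan at every stage and is better only in that its key step is unquestionably feasible.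

Key step: step 9

Assumption: the enantiomer of the phosphoric acid is chosen as the one that leads to (2R,3S)-14. The sense of induction cannot be predicted with confidence for a diene without stereocentres, so a trial run decides which one is used.

## Route

Step 1
Reactants: 1 3,4,5-tris(benzyloxy)benzoic acid
Product: 2 3,4,5-tris(benzyloxy)benzoyl chloride
Conditions: (COCl)2, N,N-dimethylformamide (cat.), CH2Cl2, 0 °C to rt; volatiles removed
Reagents that add atoms: oxalyl chloride, ClC(=O)C(=O)Cl
Why: Standard acid chloride formation through the Vilsmeier-type chloroiminium species; benzyl ethers are inert and the crude chloride serves both esterifications.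

Step 2
Reactants: 3 2,4,6-trihydroxybenzaldehyde; 2 3,4,5-tris(benzyloxy)benzoyl chloride
Product: 4 4-formyl-3,5-dihydroxyphenyl 3,4,5-tris(benzyloxy)benzoate
Conditions: i-Pr2NEt (1.05 equiv), THF, −40 to 0 °C, 2 (1.0 equiv) added slowly
Reagents that add atoms: none
Why: Base-mediated O-acylation of the most acidic hydroxyl; the 4-OH is the only one not tied into the hydrogen bond with the formyl group, so its phenoxide forms and reacts first, and limiting the chloride should hold the reaction at the mono-ester.

Step 3
Reactants: 4 4-formyl-3,5-dihydroxyphenyl 3,4,5-tris(benzyloxy)benzoate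
Product: 5 3-(benzyloxy)-4-formyl-5-hydroxyphenyl 3,4,5-tris(benzyloxy)benzoate
Conditions: BnOH (1.1 equiv), PPh3, diisopropyl azodicarboxylate, THF, 0 °C to rt
Reagents that add atoms: benzyl alcohol, OCc1ccccc1
Why: Mitsunobu etherification of one of two equivalent ortho hydroxyls; after the first alkylation the remaining hydroxyl is locked in the chelate and should not react, and the neutral medium avoids phenoxide-driven scrambling of the aryl ester.

Step 4
Reactants: 5 3-(benzyloxy)-4-formyl-5-hydroxyphenyl 3,4,5-tris(benzyloxy)benzoate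
Product: 6 3-(benzyloxy)-5-hydroxy-4-(hydroxymethyl)phenyl 3,4,5-tris(benzyloxy)benzoate
Conditions: NaBH4, THF/H2O (10:1), 0 °C, short reaction time; pH 7 phosphate buffer; product used at once without acidic silica
Reagents that add atoms: none
Why: Borohydride reduction of an aldehyde in the presence of hindered, electron-rich aryl benzoates; low temperature and a neutral quench should prevent ionisation of the salicyl alcohol.

Step 5
Reactants: 7 4-(benzyloxy)-3-hydroxybenzaldehyde; 2 3,4,5-tris(benzyloxy)benzoyl chloride
Product: 8 2-(benzyloxy)-5-formylphenyl 3,4,5-tris(benzyloxy)benzoate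
Conditions: Et3N, 4-(dimethylamino)pyridine (cat.), CH2Cl2, 0 °C to rt
Reagents that add atoms: none
Why: Nucleophile-catalysed acylation of the single free phenol; no selectivity is required.

Step 6
Reactants: 8 2-(benzyloxy)-5-formylphenyl 3,4,5-tris(benzyloxy)benzoate
Product: 9 2-(benzyloxy)-5-[(E)-3-oxoprop-1-en-1-yl]phenyl 3,4,5-tris(benzyloxy)benzoate
Conditions: Ph3P=CHCHO (1.2 equiv), toluene, 80 °C
Reagents that add atoms: (triphenylphosphoranylidene)acetaldehyde, O=CC=P(c1ccccc1)(c1ccccc1)c1ccccc1
Why: Wittig reaction of a stabilised ylide, which should give the E enal; the ylide does not attack aryl esters, and keeping it near stoichiometric limits a second homologation.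

Step 7
Reactants: 9 2-(benzyloxy)-5-[(E)-3-oxoprop-1-en-1-yl]phenyl 3,4,5-tris(benzyloxy)benzoate
Product: 10 2-(benzyloxy)-5-[(E)-2-(formyloxy)ethenyl]phenyl 3,4,5-tris(benzyloxy)benzoate
Conditions: 30% aq. H2O2, bis(2-nitrophenyl) diselenide (5 mol %), CH2Cl2, rt
Reagents that add atoms: hydrogen peroxide, OO
Why: Selenium-catalysed Baeyer–Villiger oxidation of an α,β-unsaturated aldehyde to the enol formate; the alkenyl group migrates in the Criegee adduct with retention of its geometry, so the E double bond from step 6 is kept.

Step 8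
Reactants: 10 2-(benzyloxy)-5-[(E)-2-(formyloxy)ethenyl]phenyl 3,4,5-tris(benzyloxy)benzoate
Product: 12 2-(benzyloxy)-5-[(E)-2-{[(benzyloxy)carbonyl]oxy}ethenyl]phenyl 3,4,5-tris(benzyloxy)benzoate, via potassium (E)-enolate 11 (not isolated)
Conditions: KOt-Bu (1.0 equiv), THF, −78 °C, 5 min; then BnOCOCl (1.2 equiv), −78 to −40 °C; pH 7 buffer
Reagents that add atoms: benzyl chloroformate, O=C(Cl)OCc1ccccc1
Why: Alkoxide cleavage of an enol ester gives the aldehyde enolate with its geometry intact, since no proton source is present at −78 °C, and chloroformates acylate such potassium enolates on oxygen. The unhindered formyl group should be attacked far faster than the two hindered, electron-rich aryl benzoates.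

Step 9
Reactants: 6 3-(benzyloxy)-5-hydroxy-4-(hydroxymethyl)phenyl 3,4,5-tris(benzyloxy)benzoate; 12 2-(benzyloxy)-5-[(E)-2-{[(benzyloxy)carbonyl]oxy}ethenyl]phenyl 3,4,5-tris(benzyloxy)benzoate
Product: 14 (2R,3S)-5-(benzyloxy)-2-[4-(benzyloxy)-3-{[3,4,5-tris(benzyloxy)benzoyl]oxy}phenyl]-3-{[(benzyloxy)carbonyl]oxy}chroman-7-yl 3,4,5-tris(benzyloxy)benzoate, via ortho-quinone methide 13 (not isolated)
Conditions: 3,3'-bis(2,4,6-triisopropylphenyl)-1,1'-binaphthyl-2,2'-diyl hydrogen phosphate (10 mol %; enantiomer chosen for the configuration of 14), 5 Å molecular sieves, toluene/CH2Cl2 (4:1), −20 °C; 6 (1.5 equiv) added over several hours to 12 and the acid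
Reagents that add atoms: none
Why: Proposed new method: the acid protonates the benzylic hydroxyl of 6, water leaves with help from the ortho hydroxyl and the ortho and para oxygens, and quinone methide 13 stays hydrogen-bonded through its carbonyl oxygen to the phosphate while the sieves take up the water. 13 (O1=C8a–C4a=C4) and 12 then combine in an inverse-electron-demand hetero-Diels–Alder reaction in which the enol carbon (C3) bonds to the electrophilic methylene C4 and the benzylic carbon (C2) to O1, so ring C closes in one intermolecular [4+2] event with no separate cyclisation. The closest known reaction type is the Brønsted-acid and chiral-phosphoric-acid catalysed [4+2] addition of quinone methides, made in situ from ortho-hydroxybenzyl alcohols, to styrenes, enol ethers and enamides; new here are an enol carbonate as the 2π partner and enantiocontrol without a second hydrogen bond to it. The regiochemistry should follow from the asynchronous transition state, in which positive charge builds on the carbon that the 4-benzyloxyphenyl group stabilises, the carbonate oxygen being a weak, cross-conjugated donor. C2 and C3 are set together: suprafacial addition to the E alkene gives the trans relationship, and a stepwise closure through the para-alkoxybenzyl cation would also favour the trans diequatorial ring. Because the diene has no stereocentre, the absolute configuration depends only on which face of 12 is used; on the face of 13 left open by the triisopropylphenyl walls this reduces to aryl-endo against aryl-exo approach, which the catalyst pocket must decide. Slow addition of 6 keeps 13 dilute so that it is trapped by 12 and not by ring A of 6 or 14, which the ester and the benzyl ether also deactivate.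

Step 10
Reactants: 14 (2R,3S)-5-(benzyloxy)-2-[4-(benzyloxy)-3-{[3,4,5-tris(benzyloxy)benzoyl]oxy}phenyl]-3-{[(benzyloxy)carbonyl]oxy}chroman-7-yl 3,4,5-tris(benzyloxy)benzoate
Product: 15 catechin 7,3'-di-O-gallate, (2R,3S)-3,5-dihydroxy-2-{4-hydroxy-3-[(3,4,5-trihydroxybenzoyl)oxy]phenyl}chroman-7-yl 3,4,5-trihydroxybenzoate
Conditions: H2 (1 atm), Pd(OH)2 on carbon, THF/MeOH (1:1), rt; filtration under argon, no base
Reagents that add atoms: none
Why: Hydrogenolysis cleaves the eight benzyl ethers and the benzyl carbonate, whose carbonic acid half-ester loses CO2 to free O3. The aryl esters, the cyclic C2–O1 bond and both stereocentres are expected to persist as in debenzylations of other catechin gallates, and the neutral medium avoids the O3' to O4' acyl shift.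

## Compound list

1 | 3,4,5-tris(benzyloxy)benzoic acid | OC(=O)c1cc(OCc2ccccc2)c(OCc2ccccc2)c(OCc2ccccc2)c1 | starting material
2 | 3,4,5-tris(benzyloxy)benzoyl chloride | ClC(=O)c1cc(OCc2ccccc2)c(OCc2ccccc2)c(OCc2ccccc2)c1 | intermediate
3 | 2,4,6-trihydroxybenzaldehyde | O=Cc1c(O)cc(O)cc1O | starting material
4 | 4-formyl-3,5-dihydroxyphenyl 3,4,5-tris(benzyloxy)benzoate | O=Cc1c(O)cc(OC(=O)c2cc(OCc3ccccc3)c(OCc3ccccc3)c(OCc3ccccc3)c2)cc1O | intermediate
5 | 3-(benzyloxy)-4-formyl-5-hydroxyphenyl 3,4,5-tris(benzyloxy)benzoate | O=Cc1c(O)cc(OC(=O)c2cc(OCc3ccccc3)c(OCc3ccccc3)c(OCc3ccccc3)c2)cc1OCc1ccccc1 | intermediate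
6 | 3-(benzyloxy)-5-hydroxy-4-(hydroxymethyl)phenyl 3,4,5-tris(benzyloxy)benzoate | OCc1c(O)cc(OC(=O)c2cc(OCc3ccccc3)c(OCc3ccccc3)c(OCc3ccccc3)c2)cc1OCc1ccccc1 | intermediate
7 | 4-(benzyloxy)-3-hydroxybenzaldehyde | O=Cc1ccc(OCc2ccccc2)c(O)c1 | starting material
8 | 2-(benzyloxy)-5-formylphenyl 3,4,5-tris(benzyloxy)benzoate | O=Cc1ccc(OCc2ccccc2)c(OC(=O)c2cc(OCc3ccccc3)c(OCc3ccccc3)c(OCc3ccccc3)c2)c1 | intermediate
9 | 2-(benzyloxy)-5-[(E)-3-oxoprop-1-en-1-yl]phenyl 3,4,5-tris(benzyloxy)benzoate | O=C/C=C/c1ccc(OCc2ccccc2)c(OC(=O)c2cc(OCc3ccccc3)c(OCc3ccccc3)c(OCc3ccccc3)c2)c1 | intermediate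
10 | 2-(benzyloxy)-5-[(E)-2-(formyloxy)ethenyl]phenyl 3,4,5-tris(benzyloxy)benzoate | O=CO/C=C/c1ccc(OCc2ccccc2)c(OC(=O)c2cc(OCc3ccccc3)c(OCc3ccccc3)c(OCc3ccccc3)c2)c1 | intermediate
11 | potassium (E)-2-[4-(benzyloxy)-3-{[3,4,5-tris(benzyloxy)benzoyl]oxy}phenyl]ethen-1-olate | [K+].[O-]/C=C/c1ccc(OCc2ccccc2)c(OC(=O)c2cc(OCc3ccccc3)c(OCc3ccccc3)c(OCc3ccccc3)c2)c1 | intermediate (not isolated)
12 | 2-(benzyloxy)-5-[(E)-2-{[(benzyloxy)carbonyl]oxy}ethenyl]phenyl 3,4,5-tris(benzyloxy)benzoate | O=C(OCc1ccccc1)O/C=C/c1ccc(OCc2ccccc2)c(OC(=O)c2cc(OCc3ccccc3)c(OCc3ccccc3)c(OCc3ccccc3)c2)c1 | intermediate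
13 | 5-(benzyloxy)-4-methylidene-3-oxocyclohexa-1,5-dien-1-yl 3,4,5-tris(benzyloxy)benzoate (ortho-quinone methide) | C=C1C(=O)C=C(OC(=O)c2cc(OCc3ccccc3)c(OCc3ccccc3)c(OCc3ccccc3)c2)C=C1OCc1ccccc1 | intermediate (not isolated)
14 | (2R,3S)-5-(benzyloxy)-2-[4-(benzyloxy)-3-{[3,4,5-tris(benzyloxy)benzoyl]oxy}phenyl]-3-{[(benzyloxy)carbonyl]oxy}chroman-7-yl 3,4,5-tris(benzyloxy)benzoate | O=C(Oc1cc(OCc2ccccc2)c2c(c1)O[C@H](c1ccc(OCc3ccccc3)c(OC(=O)c3cc(OCc4ccccc4)c(OCc4ccccc4)c(OCc4ccccc4)c3)c1)[C@@H](OC(=O)OCc1ccccc1)C2)c1cc(OCc2ccccc2)c(OCc2ccccc2)c(OCc2ccccc2)c1 | intermediate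
15 | catechin 7,3'-di-O-gallate, (2R,3S)-3,5-dihydroxy-2-{4-hydroxy-3-[(3,4,5-trihydroxybenzoyl)oxy]phenyl}chroman-7-yl 3,4,5-trihydroxybenzoate | O=C(Oc1cc(O)c2c(c1)O[C@H](c1ccc(O)c(OC(=O)c3cc(O)c(O)c(O)c3)c1)[C@@H](O)C2)c1cc(O)c(O)c(O)c1 | target

## Step count and least certain steps

Total step count: 10. Longest linear sequence: 7 steps (steps 1, 5, 6, 7, 8, 9, 10, from 1 to 15). The ring A branch (steps 1 to 4) joins at step 9.

**Step 9 (key step).** The most likely failure is poor discrimination between the two faces of 12, because the catalyst holds only the quinone methide and the dienophile has no hydrogen-bond donor. Further risks are a reversed orientation if the carbonate oxygen competes with the aryl group for charge stabilisation, and self-condensation of the quinone methide with ring A. The fallback uses known reaction types only and forms the same two bonds from the two aldehydes 5 and 9. Amine-catalysed oxa-Michael/aldol condensation of salicylaldehyde 5 with enal 9 (α,α-diphenylprolinol trimethylsilyl ether of the appropriate configuration, 2-nitrobenzoic acid, toluene) would give (R)-5-(benzyloxy)-2-[4-(benzyloxy)-3-{[3,4,5-tris(benzyloxy)benzoyl]oxy}phenyl]-3-formyl-2H-chromen-7-yl 3,4,5-tris(benzyloxy)benzoate F1. Decarbonylation with stoichiometric RhCl(PPh3)3 in hot toluene/benzonitrile would give the flav-3-ene, (S)-5-(benzyloxy)-2-[4-(benzyloxy)-3-{[3,4,5-tris(benzyloxy)benzoyl]oxy}phenyl]-2H-chromen-7-yl 3,4,5-tris(benzyloxy)benzoate F2. Hydroboration anti to the C2 aryl group (BH3·SMe2, THF, 0 °C) and oxidation with NaBO3·4H2O would give the trans alcohol, (2R,3S)-5-(benzyloxy)-2-[4-(benzyloxy)-3-{[3,4,5-tris(benzyloxy)benzoyl]oxy}phenyl]-3-hydroxychroman-7-yl 3,4,5-tris(benzyloxy)benzoate F3. Hydrogenolysis of F3 under the conditions of step 10 comes back to the route at 15.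

**Step 8.** tert-Butoxide or the enolate 11 may attack an aryl gallate, and any proton transfer would erode the E geometry. The fallback sets out from 10 and gives up stereoretention for separation. Mild methanolysis of the enol formate (KHCO3, MeOH/THF, 0 °C) would give 2-(benzyloxy)-5-(2-oxoethyl)phenyl 3,4,5-tris(benzyloxy)benzoate F4. Amine-mediated O-acylation (BnOCOCl, Et3N, 4-(dimethylamino)pyridine, CH2Cl2) would give the enol carbonate as a geometric mixture, from which the E isomer is separated by crystallisation or chromatography. The route is regained at 12.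

**Step 7.** The peroxyseleninic acid may epoxidise the electron-rich double bond of 10, hydrogen may migrate instead of the alkenyl group, or the enol formate may hydrolyse in the wet medium. The fallback sets out from 8 and drops steps 6 and 7. Wittig methoxymethylenation (Ph3P=CHOMe from (methoxymethyl)triphenylphosphonium chloride and KN(SiMe3)2, THF, −78 °C) would give 2-(benzyloxy)-5-(2-methoxyethenyl)phenyl 3,4,5-tris(benzyloxy)benzoate F5 as an E/Z mixture. Hydrolysis with aqueous HCl in THF would give the aldehyde F4 described under step 8, which is taken on in the same way to 12.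

**Step 4.** Ionisation of 6 during reduction or isolation may lead to over-reduction to the methyl compound or to self-condensation, because the benzylic position is flanked by two oxygen donors. The fallback sets out from 5 and stores ring A as a benzylic ether. Reduction with NaBH4 in ethanol, then holding the crude product in ethanol with a trace of acetic acid, should let the solvent trap the quinone methide to give 3-(benzyloxy)-4-(ethoxymethyl)-5-hydroxyphenyl 3,4,5-tris(benzyloxy)benzoate F6. Ortho-hydroxybenzyl ethers are established quinone methide precursors; F6 would replace 6 in step 9, lose ethanol to 13, and return to the route at 14.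

**Step 3.** The chelated phenol may react sluggishly, the reaction may not stop at mono-benzylation, or the aryl ester may scramble. The fallback sets out from 4 and omits the O5 benzyl group altogether. Reduction as in step 4 would give the mirror-symmetric triol, 3,5-dihydroxy-4-(hydroxymethyl)phenyl 3,4,5-tris(benzyloxy)benzoate F7, in which either ortho hydroxyl leads to the same quinone methide. Under the conditions of step 9 this would pass through 5-hydroxy-4-methylidene-3-oxocyclohexa-1,5-dien-1-yl 3,4,5-tris(benzyloxy)benzoate F8 (not isolated) and add 12 to give (2R,3S)-2-[4-(benzyloxy)-3-{[3,4,5-tris(benzyloxy)benzoyl]oxy}phenyl]-3-{[(benzyloxy)carbonyl]oxy}-5-hydroxychroman-7-yl 3,4,5-tris(benzyloxy)benzoate F9. Hydrogenolysis of F9 under the conditions of step 10 comes back to the route at 15.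

## Further compounds

F1 | step 9 | (R)-5-(benzyloxy)-2-[4-(benzyloxy)-3-{[3,4,5-tris(benzyloxy)benzoyl]oxy}phenyl]-3-formyl-2H-chromen-7-yl 3,4,5-tris(benzyloxy)benzoate | O=C(Oc1cc(OCc2ccccc2)c2c(c1)O[C@H](c1ccc(OCc3ccccc3)c(OC(=O)c3cc(OCc4ccccc4)c(OCc4ccccc4)c(OCc4ccccc4)c3)c1)C(C=O)=C2)c1cc(OCc2ccccc2)c(OCc2ccccc2)c(OCc2ccccc2)c1
F2 | step 9 | (S)-5-(benzyloxy)-2-[4-(benzyloxy)-3-{[3,4,5-tris(benzyloxy)benzoyl]oxy}phenyl]-2H-chromen-7-yl 3,4,5-tris(benzyloxy)benzoate | O=C(Oc1cc(OCc2ccccc2)c2c(c1)O[C@H](c1ccc(OCc3ccccc3)c(OC(=O)c3cc(OCc4ccccc4)c(OCc4ccccc4)c(OCc4ccccc4)c3)c1)C=C2)c1cc(OCc2ccccc2)c(OCc2ccccc2)c(OCc2ccccc2)c1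
F3 | step 9 | (2R,3S)-5-(benzyloxy)-2-[4-(benzyloxy)-3-{[3,4,5-tris(benzyloxy)benzoyl]oxy}phenyl]-3-hydroxychroman-7-yl 3,4,5-tris(benzyloxy)benzoate | O=C(Oc1cc(OCc2ccccc2)c2c(c1)O[C@H](c1ccc(OCc3ccccc3)c(OC(=O)c3cc(OCc4ccccc4)c(OCc4ccccc4)c(OCc4ccccc4)c3)c1)[C@@H](O)C2)c1cc(OCc2ccccc2)c(OCc2ccccc2)c(OCc2ccccc2)c1
F4 | step 8 | 2-(benzyloxy)-5-(2-oxoethyl)phenyl 3,4,5-tris(benzyloxy)benzoate | O=CCc1ccc(OCc2ccccc2)c(OC(=O)c2cc(OCc3ccccc3)c(OCc3ccccc3)c(OCc3ccccc3)c2)c1
F5 | step 7 | 2-(benzyloxy)-5-(2-methoxyethenyl)phenyl 3,4,5-tris(benzyloxy)benzoate (E/Z mixture) | COC=Cc1ccc(OCc2ccccc2)c(OC(=O)c2cc(OCc3ccccc3)c(OCc3ccccc3)c(OCc3ccccc3)c2)c1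
F6 | step 4 | 3-(benzyloxy)-4-(ethoxymethyl)-5-hydroxyphenyl 3,4,5-tris(benzyloxy)benzoate | CCOCc1c(O)cc(OC(=O)c2cc(OCc3ccccc3)c(OCc3ccccc3)c(OCc3ccccc3)c2)cc1OCc1ccccc1
F7 | step 3 | 3,5-dihydroxy-4-(hydroxymethyl)phenyl 3,4,5-tris(benzyloxy)benzoate | OCc1c(O)cc(OC(=O)c2cc(OCc3ccccc3)c(OCc3ccccc3)c(OCc3ccccc3)c2)cc1O
F8 | step 3 | 5-hydroxy-4-methylidene-3-oxocyclohexa-1,5-dien-1-yl 3,4,5-tris(benzyloxy)benzoate | C=C1C(=O)C=C(OC(=O)c2cc(OCc3ccccc3)c(OCc3ccccc3)c(OCc3ccccc3)c2)C=C1O
F9 | step 3 | (2R,3S)-2-[4-(benzyloxy)-3-{[3,4,5-tris(benzyloxy)benzoyl]oxy}phenyl]-3-{[(benzyloxy)carbonyl]oxy}-5-hydroxychroman-7-yl 3,4,5-tris(benzyloxy)benzoate | O=C(Oc1cc(O)c2c(c1)O[C@H](c1ccc(OCc3ccccc3)c(OC(=O)c3cc(OCc4ccccc4)c(OCc4ccccc4)c(OCc4ccccc4)c3)c1)[C@@H](OC(=O)OCc1ccccc1)C2)c1cc(OCc2ccccc2)c(OCc2ccccc2)c(OCc2ccccc2)c1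
A1 | alternative 1 | 5-[(triisopropylsilyl)oxy]cyclohexane-1,3-dione | O=C1CC(O[Si](C(C)C)(C(C)C)C(C)C)CC(=O)C1
A2 | alternative 1 | (2R,3S)-3-[4-(benzyloxy)-3-(triisopropylsilyloxy)phenyl]oxirane-2-carbaldehyde | O=C[C@@H]1O[C@H]1c1ccc(OCc2ccccc2)c(O[Si](C(C)C)(C(C)C)C(C)C)c1
A3 | alternative 1 | (2R,3S)-2-[4-(benzyloxy)-3-(triisopropylsilyloxy)phenyl]-3-hydroxy-7-(triisopropylsilyloxy)-2,3,4,6,7,8-hexahydro-5H-chromen-5-one (both C7 epimers) | O=C1CC(O[Si](C(C)C)(C(C)C)C(C)C)CC2=C1C[C@H](O)[C@@H](c1ccc(OCc3ccccc3)c(O[Si](C(C)C)(C(C)C)C(C)C)c1)O2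
A4 | alternative 2 | 1-(benzyloxy)-3-{[(1S)-1-[4-(benzyloxy)-3-(methoxymethoxy)phenyl]prop-2-en-1-yl]oxy}-2-ethenyl-5-(methoxymethoxy)benzene | C=Cc1c(OCc2ccccc2)cc(OCOC)cc1O[C@H](c1ccc(OCc2ccccc2)c(OCOC)c1)C=C
A5 | alternative 2 | (S)-5-(benzyloxy)-2-[4-(benzyloxy)-3-(methoxymethoxy)phenyl]-7-(methoxymethoxy)-2H-chromene | COCOc1cc(OCc2ccccc2)c2c(c1)O[C@H](c1ccc(OCc3ccccc3)c(OCOC)c1)C=C2
A6 | alternative 3 | 3-[(tert-butyldimethylsilyl)oxy]buta-1,3-dien-2-yl 3,4,5-tris(benzyloxy)benzoate | C=C(O[Si](C)(C)C(C)(C)C)C(=C)OC(=O)c1cc(OCc2ccccc2)c(OCc2ccccc2)c(OCc2ccccc2)c1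
A7 | alternative 3 | (4S)-4-(benzyloxy)-5-[2-(benzyloxy)-4,6-bis(methoxymethoxy)phenyl]pent-1-yn-3-one | C#CC(=O)[C@@H](OCc1ccccc1)Cc1c(OCOC)cc(OCOC)cc1OCc1ccccc1
A8 | alternative 3 | 5-{(S)-2-(benzyloxy)-3-[2-(benzyloxy)-4,6-bis(methoxymethoxy)phenyl]propanoyl}-2-(tert-butyldimethylsilyloxy)cyclohexa-1,4-dien-1-yl 3,4,5-tris(benzyloxy)benzoate | O=C(C1=CCC(O[Si](C)(C)C(C)(C)C)=C(OC(=O)c2cc(OCc3ccccc3)c(OCc3ccccc3)c(OCc3ccccc3)c2)C1)[C@@H](OCc1ccccc1)Cc1c(OCOC)cc(OCOC)cc1OCc1ccccc1
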